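Retrosynthetic cuts, in order: the aryl angelate C(=O)–O bond; the oxirane O–CH2 bond (back to a tertiary alcohol and a primary tosylate); the two alkyl ester C(=O)–O bonds (benzylic and acyloxymethyl); the aryl–C(quaternary) bond (back to an aryl iodide and 2,2-dimethyl-1,3-dioxan-5-one).
Enabling feature: the quaternary oxirane carbon carries the ring O, the benzene ring and two CH2–O arms (the oxirane CH2 and the acyloxymethyl CH2). It is a stereocentre only because these arms differ, so it maps onto the prochiral carbinol carbon of a 2-arylpropane-1,2,3-triol with two enantiotopic CH2OH groups.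
Forward: the benzene ring is bought; arylmagnesium addition joins it to the C3 unit; ester reduction and acetonide hydrolysis expose the tetraol; a lipase installs both (R)-2-methylbutanoates; tosylation and base close the oxirane (the only ring formed); a fluoride-triggered silyl-to-angeloyl exchange ends the route.
Stereochemistry: both acyl centres come unchanged from (R)-2-methylbutanoic acid; the (R) oxirane centre comes from the lipase's choice of the pro-R arm and is not touched again, because ring closure takes place at CH2; the Z alkene comes from angelic acid.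
Key step: step 6

Assumption: Candida antarctica lipase B is taken to acylate the pro-R hydroxymethyl arm of 7, as the (R) oxirane centre requires; this sense cannot be read from the structure and is to be confirmed on the first run.

Step 1
Reactants: 1 methyl 3-hydroxy-4-iodobenzoate
Product: 2 methyl 3-(tert-butyldimethylsilyloxy)-4-iodobenzoate
Conditions: TBSCl, imidazole, DMF, 0 °C → rt
Reagents that add atoms: tert-butyldimethylsilyl chloride, CC(C)(C)[Si](C)(C)Cl
Why: Imidazole-promoted O-silylation of the phenol masks the acidic OH before the organomagnesium step and gives an aryl silyl ether that fluoride alone can later cleave.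

Step 2
Reactants: 2 methyl 3-(tert-butyldimethylsilyloxy)-4-iodobenzoate; 3 2,2-dimethyl-1,3-dioxan-5-one
Product: 5 methyl 3-(tert-butyldimethylsilyloxy)-4-(5-hydroxy-2,2-dimethyl-1,3-dioxan-5-yl)benzoate, via arylmagnesium chloride 4 (not isolated)
Conditions: i-PrMgCl·LiCl, THF, −40 °C; then 3, LaCl3·2LiCl, −40 → 0 °C; aq. NH4Cl
Reagents that add atoms: none
Why: Iodine–magnesium exchange is fast at −40 °C on an aryl iodide with a para ester and an ortho oxygen and spares the methyl ester, and the LaCl3·2LiCl-promoted Grignard 1,2-addition to the symmetric ketone should outrun enolisation, so the aryl–C bond forms without creating a stereocentre.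

Step 3
Reactants: 5 methyl 3-(tert-butyldimethylsilyloxy)-4-(5-hydroxy-2,2-dimethyl-1,3-dioxan-5-yl)benzoate
Product: 6 5-[2-(tert-butyldimethylsilyloxy)-4-(hydroxymethyl)phenyl]-2,2-dimethyl-1,3-dioxan-5-ol
Conditions: i-Bu2AlH (3.5 equiv), CH2Cl2, −78 → 0 °C; aq. potassium sodium tartrate (KNaC4H4O6)
Reagents that add atoms: none
Why: Hydride reduction of the benzoate ester with i-Bu2AlH gives the benzylic alcohol at low temperature and should leave the aryl silyl ether, the acetonide and the tertiary alcohol (held as its aluminium alkoxide) intact.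

Step 4
Reactants: 6 5-[2-(tert-butyldimethylsilyloxy)-4-(hydroxymethyl)phenyl]-2,2-dimethyl-1,3-dioxan-5-ol
Product: 7 2-[2-(tert-butyldimethylsilyloxy)-4-(hydroxymethyl)phenyl]propane-1,2,3-triol
Conditions: AcOH/THF/H2O (3:1:1), rt to 40 °C
Reagents that add atoms: none
Why: Acid-catalysed acetal hydrolysis in excess water frees the two enantiotopic hydroxymethyl groups, while the aryl silyl ether, which is more stable to acid than to base, should survive; the carbinol carbon stays prochiral.

Step 5
Reactants: 8 (R)-2-methylbutanoic acid
Product: 9 vinyl (R)-2-methylbutanoate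
Conditions: Pd(OAc)2 (cat.), KOH (cat.), vinyl acetate (solvent), rt; distillation
Reagents that add atoms: vinyl acetate, C=COC(C)=O
Why: Pd(OAc)2-catalysed transvinylation (vinyl interchange) with excess vinyl acetate converts the acid into its vinyl ester without touching the α-C–H bond, so the (R) centre is carried over unchanged.

Step 6
Reactants: 7 2-[2-(tert-butyldimethylsilyloxy)-4-(hydroxymethyl)phenyl]propane-1,2,3-triol; 9 vinyl (R)-2-methylbutanoate
Product: 11 (2R)-2-[2-(tert-butyldimethylsilyloxy)-4-({[(2R)-2-methylbutanoyl]oxy}methyl)phenyl]-2,3-dihydroxypropyl (2R)-2-methylbutanoate, via benzylic monoester 10 (not isolated)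
Conditions: immobilised Candida antarctica lipase B, 9 (3 equiv), t-BuOMe, 30 °C; enzyme filtered off once 10 is consumed
Reagents that add atoms: none
Why: The catalytic serine is acylated by vinyl ester 9 with loss of vinyl alcohol, which tautomerises to acetaldehyde and makes each transfer irreversible, and the acyl-enzyme then passes the (R)-2-methylbutanoyl group to a primary hydroxyl. The closest known reaction type is the lipase-catalysed irreversible transesterification that desymmetrises prochiral 2-substituted propane-1,3-diols and 2-substituted glycerols with vinyl esters. No ring closes; two O–acyl bonds form, first at the unhindered benzylic alcohol (10) and then at one hydroxymethyl arm. The new carbinol stereocentre is under catalyst control: the chiral alcohol pocket should bring only the pro-R arm to the acyl-serine, which gives the (R) configuration, while both acyl stereocentres arrive intact from 9. The step needs site selectivity, arm selectivity and a stop before the last primary hydroxyl reacts; a serine hydrolase does not accept the tertiary alcohol or the silylated phenol, and the remaining neopentylic arm should react more slowly, its slow over-acylation consuming mainly the minor arm isomer. Because the acyl groups are homochiral the two arm isomers are diastereomers, so the outcome can be read by NMR or achiral HPLC, and the α-branched ester should migrate between the arms more slowly than an acetate.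

Step 7
Reactants: 11 (2R)-2-[2-(tert-butyldimethylsilyloxy)-4-({[(2R)-2-methylbutanoyl]oxy}methyl)phenyl]-2,3-dihydroxypropyl (2R)-2-methylbutanoate
Product: 12 (2S)-2-[2-(tert-butyldimethylsilyloxy)-4-({[(2R)-2-methylbutanoyl]oxy}methyl)phenyl]-2-hydroxy-3-(tosyloxy)propyl (2R)-2-methylbutanoate
Conditions: TsCl, Et3N, Me3N·HCl (cat.), CH2Cl2, 0 °C; run directly after step 6
Reagents that add atoms: p-toluenesulfonyl chloride, Cc1ccc(cc1)S(=O)(=O)Cl
Why: Amine-promoted O-sulfonylation is selective for the primary over the tertiary benzylic hydroxyl, and doing it promptly at 0 °C fixes the arm assignment before acyl migration can scramble the carbinol centre, whose descriptor becomes (S) only through the change in CIP priorities.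

Step 8
Reactants: 12 (2S)-2-[2-(tert-butyldimethylsilyloxy)-4-({[(2R)-2-methylbutanoyl]oxy}methyl)phenyl]-2-hydroxy-3-(tosyloxy)propyl (2R)-2-methylbutanoate
Product: 14 {(2R)-2-[2-(tert-butyldimethylsilyloxy)-4-({[(2R)-2-methylbutanoyl]oxy}methyl)phenyl]oxiran-2-yl}methyl (2R)-2-methylbutanoate, via sodium alkoxide 13 (not isolated)
Conditions: NaH (1.1 equiv), THF, 0 °C
Reagents that add atoms: none
Why: Deprotonation of the tertiary alcohol triggers an intramolecular Williamson etherification (3-exo-tet displacement of tosylate at the CH2 carbon), which should close the oxirane faster than the alkoxide attacks an ester or the silyl group and leaves the quaternary centre, now (R) by descriptor, untouched.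

Step 9
Reactants: 15 angelic acid [(2Z)-2-methylbut-2-enoic acid]
Product: 16 (2Z)-2-methylbut-2-enoic 2,4,6-trichlorobenzoic anhydride
Conditions: 2,4,6-trichlorobenzoyl chloride, Et3N, THF, 0 °C → rt; filtered solution used directly
Reagents that add atoms: 2,4,6-trichlorobenzoyl chloride, O=C(Cl)c1c(Cl)cc(Cl)cc1Cl
Why: Acylation of the angelate anion by the hindered acid chloride gives the Yamaguchi-type mixed anhydride with an amine base only and no nucleophilic catalyst, which is what should keep the Z alkene from isomerising to the tiglate.

Step 10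
Reactants: 14 {(2R)-2-[2-(tert-butyldimethylsilyloxy)-4-({[(2R)-2-methylbutanoyl]oxy}methyl)phenyl]oxiran-2-yl}methyl (2R)-2-methylbutanoate; 16 (2Z)-2-methylbut-2-enoic 2,4,6-trichlorobenzoic anhydride
Product: 18 2-[(2R)-2-({[(2R)-2-methylbutanoyl]oxy}methyl)oxiran-2-yl]-5-({[(2R)-2-methylbutanoyl]oxy}methyl)phenyl (2Z)-2-methylbut-2-enoate, via tetrabutylammonium phenoxide 17 (not isolated)
Conditions: Bu4NF (1.0 M in THF, 1.05 equiv), THF, −78 °C, 10 min; then 16 (1.5 equiv), −78 → −20 °C
Reagents that add atoms: none
Why: Fluoride desilylation of the aryl silyl ether at low temperature frees a phenoxide that undergoes nucleophilic acyl substitution at the less hindered angeloyl carbonyl of the mixed anhydride before it can open the neighbouring oxirane, so the target should form with all three stereocentres and the Z alkene unchanged.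

Compound list
1 | methyl 3-hydroxy-4-iodobenzoate | COC(=O)c1ccc(I)c(O)c1 | starting material
2 | methyl 3-(tert-butyldimethylsilyloxy)-4-iodobenzoate | COC(=O)c1ccc(I)c(O[Si](C)(C)C(C)(C)C)c1 | intermediate
3 | 2,2-dimethyl-1,3-dioxan-5-one | CC1(C)OCC(=O)CO1 | starting material
4 | [2-(tert-butyldimethylsilyloxy)-4-(methoxycarbonyl)phenyl]magnesium chloride, LiCl complex, formed in situ | COC(=O)c1ccc([Mg]Cl)c(O[Si](C)(C)C(C)(C)C)c1 | intermediate
5 | methyl 3-(tert-butyldimethylsilyloxy)-4-(5-hydroxy-2,2-dimethyl-1,3-dioxan-5-yl)benzoate | COC(=O)c1ccc(C2(O)COC(C)(C)OC2)c(O[Si](C)(C)C(C)(C)C)c1 | intermediate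
6 | 5-[2-(tert-butyldimethylsilyloxy)-4-(hydroxymethyl)phenyl]-2,2-dimethyl-1,3-dioxan-5-ol | OCc1ccc(C2(O)COC(C)(C)OC2)c(O[Si](C)(C)C(C)(C)C)c1 | intermediate
7 | 2-[2-(tert-butyldimethylsilyloxy)-4-(hydroxymethyl)phenyl]propane-1,2,3-triol | CC(C)(C)[Si](C)(C)Oc1cc(CO)ccc1C(O)(CO)CO | intermediate
8 | (R)-2-methylbutanoic acid | CC[C@@H](C)C(=O)O | starting material
9 | vinyl (R)-2-methylbutanoate | C=COC(=O)[C@H](C)CC | intermediate
10 | [3-(tert-butyldimethylsilyloxy)-4-(1,2,3-trihydroxypropan-2-yl)phenyl]methyl (2R)-2-methylbutanoate, formed in situ | CC(C)(C)[Si](C)(C)Oc1cc(COC(=O)[C@H](C)CC)ccc1C(O)(CO)CO | intermediate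
11 | (2R)-2-[2-(tert-butyldimethylsilyloxy)-4-({[(2R)-2-methylbutanoyl]oxy}methyl)phenyl]-2,3-dihydroxypropyl (2R)-2-methylbutanoate | CC(C)(C)[Si](C)(C)Oc1cc(COC(=O)[C@H](C)CC)ccc1[C@](O)(COC(=O)[C@H](C)CC)CO | intermediate
12 | (2S)-2-[2-(tert-butyldimethylsilyloxy)-4-({[(2R)-2-methylbutanoyl]oxy}methyl)phenyl]-2-hydroxy-3-(tosyloxy)propyl (2R)-2-methylbutanoate | CC(C)(C)[Si](C)(C)Oc1cc(COC(=O)[C@H](C)CC)ccc1[C@](O)(COC(=O)[C@H](C)CC)COS(=O)(=O)c1ccc(C)cc1 | intermediate
13 | sodium alkoxide of 12 at the tertiary oxygen, formed in situ | CC(C)(C)[Si](C)(C)Oc1cc(COC(=O)[C@H](C)CC)ccc1[C@]([O-])(COC(=O)[C@H](C)CC)COS(=O)(=O)c1ccc(C)cc1.[Na+] | intermediate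
14 | {(2R)-2-[2-(tert-butyldimethylsilyloxy)-4-({[(2R)-2-methylbutanoyl]oxy}methyl)phenyl]oxiran-2-yl}methyl (2R)-2-methylbutanoate | CC(C)(C)[Si](C)(C)Oc1cc(COC(=O)[C@H](C)CC)ccc1[C@]1(COC(=O)[C@H](C)CC)CO1 | intermediate
15 | angelic acid, (2Z)-2-methylbut-2-enoic acid | C/C=C(/C)C(=O)O | starting material
16 | (2Z)-2-methylbut-2-enoic 2,4,6-trichlorobenzoic anhydride | C/C=C(/C)C(=O)OC(=O)c1c(Cl)cc(Cl)cc1Cl | intermediate
17 | tetrabutylammonium phenoxide of desilylated 14, formed in situ | [O-]c1cc(COC(=O)[C@H](C)CC)ccc1[C@]1(COC(=O)[C@H](C)CC)CO1.CCCC[N+](CCCC)(CCCC)CCCC | intermediate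
18 | 2-[(2R)-2-({[(2R)-2-methylbutanoyl]oxy}methyl)oxiran-2-yl]-5-({[(2R)-2-methylbutanoyl]oxy}methyl)phenyl (2Z)-2-methylbut-2-enoate (CNP0166772.1) | C/C=C(/C)C(=O)Oc1cc(COC(=O)[C@H](C)CC)ccc1[C@]1(COC(=O)[C@H](C)CC)CO1 | target

Total step count: 10. Longest linear sequence: 8 steps (steps 1, 2, 3, 4, 6, 7, 8 and 10, from compound 1); steps 5 and 9 prepare the two acyl donors.

Steps most likely to fail

Step 6. The acyl-enzyme may deliver the acyl group to the pro-S arm or discriminate the arms poorly, and the slow α-branched donor may allow over-acylation of the second arm to erode the result. The fallback sets out from 7 and comes back at 11 by running the enzyme in the hydrolytic direction. Steglich esterification of 7 with acid 8 (DIC, DMAP cat., CH2Cl2, 0 °C) should acylate all three primary hydroxyls and give the tris-ester F1. Hydrolysis of F1 with the same immobilised lipase in pH 7 phosphate buffer/acetone should remove the unhindered benzylic ester and the ester on the arm the enzyme prefers. That leaves the ester on the other arm, the sense opposite to direct acylation, in the (R)-configured triol monoester F2. A short second exposure of F2 to the lipase and 9, in which the benzylic alcohol should react well before the hindered arm, restores the benzylic ester and returns to 11; any over-acylated material is F1 and can be recycled.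

Step 10. The phenoxide freed next to the benzylic oxirane may open it (ring closure onto the oxirane CH2 or quinone-methide formation) before it is acylated, and basic conditions may isomerise the angelate to the tiglate. The fallback sets out from 11 and arrives at 18, with the order changed so that the oxirane is made last and under neutral conditions. The same fluoride-triggered exchange (Bu4NF, then 16, THF, −78 °C) applied to diol 11 should give the aryl angelate diol F3, in which the phenoxide has no oxirane to attack. Mitsunobu cyclodehydration (PPh3, DIAD, THF, 0 °C) should then activate the primary hydroxyl as its oxyphosphonium salt, and the tertiary hydroxyl displaces it. This closes the oxirane at the CH2 carbon with the quaternary centre untouched and gives 18 without passing through 12, 13, 14 and 17.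

Step 2. The basic arylmagnesium reagent may deprotonate ketone 3 (enolisation) instead of adding, or add too slowly past the ortho silyloxy group, so that only protodeiodinated ester is recovered. The fallback sets out from 2 and comes back at 7, replacing the enolisable ketone by a non-enolisable and more electrophilic C3 unit. The same arylmagnesium species 4 is added at −78 °C to diethyl 2-oxomalonate and should give the diethyl aryl(hydroxy)malonate F4. LiBH4 (THF/MeOH, 0 °C → rt) should then reduce the two ethyl esters and the methyl benzoate in one operation to tetraol 7, which bypasses 5 and 6.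

Further compounds
F1 | step 6 | 2-[2-(tert-butyldimethylsilyloxy)-4-({[(2R)-2-methylbutanoyl]oxy}methyl)phenyl]-2-hydroxypropane-1,3-diyl bis[(2R)-2-methylbutanoate] | CC(C)(C)[Si](C)(C)Oc1cc(COC(=O)[C@H](C)CC)ccc1C(O)(COC(=O)[C@H](C)CC)COC(=O)[C@H](C)CC
F2 | step 6 | (2R)-2-[2-(tert-butyldimethylsilyloxy)-4-(hydroxymethyl)phenyl]-2,3-dihydroxypropyl (2R)-2-methylbutanoate | CC(C)(C)[Si](C)(C)Oc1cc(CO)ccc1[C@](O)(COC(=O)[C@H](C)CC)CO
F3 | step 10 | 2-[(2R)-1,2-dihydroxy-3-{[(2R)-2-methylbutanoyl]oxy}propan-2-yl]-5-({[(2R)-2-methylbutanoyl]oxy}methyl)phenyl (2Z)-2-methylbut-2-enoate | C/C=C(/C)C(=O)Oc1cc(COC(=O)[C@H](C)CC)ccc1[C@](O)(COC(=O)[C@H](C)CC)CO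
F4 | step 2 | diethyl 2-[2-(tert-butyldimethylsilyloxy)-4-(methoxycarbonyl)phenyl]-2-hydroxypropanedioate | CCOC(=O)C(O)(C(=O)OCC)c1ccc(C(=O)OC)cc1O[Si](C)(C)C(C)(C)C
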